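**Retrosynthetic overview**

- The (E)-enyne is installed last from the terminal alkene 16 by cross-metathesis with (E)-but-2-enal and a one-carbon diazo homologation.
- The oxane 16 comes from the 2,5-cis oxolanyl carbinol 13 by a 1,2-oxygen-shift ring expansion, terminated by chloride: the ring oxygen moves from C10 to C9 and Cl enters at C10.
- 13 comes from methyl ketone 8 and (R)-2-chloropent-4-enal by an α-chloroaldehyde aldol (C6, C7), then an Evans–Tishchenko reduction (C7 acetate, C9 alcohol).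
- 8 comes from butanal and 3-methylbut-3-en-2-one: α-chloroaldehyde aldol, 1,3-anti reduction, chloride displacement to the oxolane, OH→Br inversion, ozonolysis.
- Ring order: the oxolane (O, C10–C13) is closed first (step 3) and is expanded to the oxane (O, C9–C13) in step 8.

Positions are numbered along the C15 chain of the target: C1 is the alkyne CH and C15 the ethyl CH3.

Assumption: the (2S,5S) antipode of 2,5-diphenylpyrrolidine is taken to give the (R)-α-chloroaldehydes; if the sense is the reverse, its mirror image is used.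

**Route**

Step 1
Reactants: 1 butanal; 2 3-methylbut-3-en-2-one
Product: 4 (5S,6R)-6-chloro-5-hydroxy-2-methyloct-1-en-3-one, via (R)-2-chlorobutanal 3 (not isolated)
Conditions: NCS, (2S,5S)-2,5-diphenylpyrrolidine (10 mol%), CH2Cl2, 0 °C to rt; pentane, filter; crude 3 added to the lithium enolate of 2 (LiN(iPr)2, THF, −78 °C); AcOH, −78 °C
Reagents that add atoms: N-chlorosuccinimide, O=C1CCC(=O)N1Cl
Why: Enamine-catalysed α-chlorination sets C13 (R), and the kinetic lithium enolate of the methyl ketone adds to the α-chloroaldehyde under Cornforth–Felkin control (aldol addition) to give the 1,2-anti chlorohydrin, setting C12 (S).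

Step 2
Reactants: 4 (5S,6R)-6-chloro-5-hydroxy-2-methyloct-1-en-3-one
Product: 5 (3S,5S,6R)-6-chloro-2-methyloct-1-ene-3,5-diol
Conditions: Me4NBH(OAc)3, MeCN/AcOH, −40 to −20 °C
Reagents that add atoms: none
Why: Evans–Saksena hydroxyl-directed reduction delivers hydride intramolecularly through a chair alkoxyborohydride and gives the 1,3-anti diol, setting C10 (S).

Step 3
Reactants: 5 (3S,5S,6R)-6-chloro-2-methyloct-1-ene-3,5-diol
Product: 6 (2S,3S,5S)-2-ethyl-5-(prop-1-en-2-yl)oxolan-3-ol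
Conditions: AgOSO2CF3, Ag2O, THF, 50 °C
Reagents that add atoms: none
Why: Silver-assisted 5-exo-tet Williamson-type displacement of the C13 chloride by the C10 hydroxyl goes with inversion, which fixes C13 (S) and the 2,5-cis oxolane with no facial choice involved.

Step 4
Reactants: 6 (2S,3S,5S)-2-ethyl-5-(prop-1-en-2-yl)oxolan-3-ol
Product: 7 (2S,3R,5S)-3-bromo-2-ethyl-5-(prop-1-en-2-yl)oxolane
Conditions: CBr4, (n-C8H17)3P, toluene, 70 °C
Reagents that add atoms: carbon tetrabromide, BrC(Br)(Br)Br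
Why: Appel bromination: bromide displaces the alkoxyphosphonium from the open face of the all-cis oxolane (SN2 inversion), setting C12 (R) with bromine trans to both ring substituents.

Step 5
Reactants: 7 (2S,3R,5S)-3-bromo-2-ethyl-5-(prop-1-en-2-yl)oxolane
Product: 8 1-[(2S,4R,5S)-4-bromo-5-ethyloxolan-2-yl]ethan-1-one
Conditions: O3, CH2Cl2/MeOH, −78 °C; Me2S
Reagents that add atoms: ozone, [O-][O+]=O
Why: Ozonolysis of the 1,1-disubstituted alkene unmasks the methyl ketone under neutral conditions, so the epimerisable C10 centre is not disturbed.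

Step 6
Reactants: 8 1-[(2S,4R,5S)-4-bromo-5-ethyloxolan-2-yl]ethan-1-one; 9 pent-4-enal
Product: 11 (3S,4R)-1-[(2S,4R,5S)-4-bromo-5-ethyloxolan-2-yl]-4-chloro-3-hydroxyhept-6-en-1-one, via (R)-2-chloropent-4-enal 10 (not isolated)
Conditions: 9, NCS, (2S,5S)-2,5-diphenylpyrrolidine (10 mol%), CH2Cl2, 0 °C to rt; pentane, filter; crude 10 (1.5 equiv) added to the lithium enolate of 8 (LiN(iPr)2, THF, −78 °C); AcOH, −78 °C
Reagents that add atoms: N-chlorosuccinimide, O=C1CCC(=O)N1Cl
Why: Enamine-catalysed α-chlorination sets C6 (R), and the methyl-side kinetic enolate of 8 adds to the α-chloroaldehyde under Cornforth–Felkin control (aldol addition) to give the 1,2-anti chlorohydrin, setting C7 (S).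

Step 7
Reactants: 11 (3S,4R)-1-[(2S,4R,5S)-4-bromo-5-ethyloxolan-2-yl]-4-chloro-3-hydroxyhept-6-en-1-one; 12 acetaldehyde
Product: 13 (1S,3S,4R)-1-[(2S,4R,5S)-4-bromo-5-ethyloxolan-2-yl]-4-chloro-1-hydroxyhept-6-en-3-yl acetate
Conditions: SmI2 (30 mol%), THF, −10 °C
Reagents that add atoms: none
Why: Evans–Tishchenko reduction: the samarium-bound hemiacetal formed from acetaldehyde on the C7 oxygen transfers hydride to the C9 ketone through a chair six-membered transition state, which gives the 1,3-anti C9 (S) alcohol and leaves the acetate on C7.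

Step 8
Reactants: 13 (1S,3S,4R)-1-[(2S,4R,5S)-4-bromo-5-ethyloxolan-2-yl]-4-chloro-1-hydroxyhept-6-en-3-yl acetate
Product: 16 (2S,3R)-1-[(2R,3R,5R,6S)-5-bromo-3-chloro-6-ethyloxan-2-yl]-3-chlorohex-5-en-2-yl acetate, via chloromethanesulfonate ester 14 (not isolated), via 1-oxoniabicyclo[3.1.0]hexane ion 15 (not isolated)
Conditions: ClCH2SO2Cl, 2,6-lutidine, CH2Cl2, 0 °C; then ZnCl2, Bu4NCl, ClCH2CH2Cl, 50 °C
Reagents that add atoms: tetrabutylammonium chloride, CCCC[N+](CCCC)(CCCC)CCCC.[Cl-]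
Why: Proposed new method: the ring oxygen displaces the zinc-activated C9 sulfonate from the back (inversion, C9 becomes R) to give the bicyclic oxonium ion 15, and a weakly nucleophilic chlorozincate chloride then opens it at the ring-fusion carbon C10 anti to oxygen (inversion, C10 becomes R), so the 2,5-cis oxolane becomes the 2,6-cis oxane with axial chlorine in one stereospecific 1,2-oxygen shift; the closest known reaction type is the Nakata chloromethanesulfonate/Zn(OAc)2 oxolane-to-oxane expansion terminated by carboxylate or water (and the prolinol to 3-chloropiperidine aziridinium expansion), and the new element is termination by chloride to create the C–Cl stereocentre, with attack at C10 favoured because it releases the strain of both small rings and because any C9 chloride can re-enter the same ion on warming.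

Step 9
Reactants: 16 (2S,3R)-1-[(2R,3R,5R,6S)-5-bromo-3-chloro-6-ethyloxan-2-yl]-3-chlorohex-5-en-2-yl acetate; 17 (E)-but-2-enal
Product: 18 (2S,3R,5E)-1-[(2R,3R,5R,6S)-5-bromo-3-chloro-6-ethyloxan-2-yl]-3-chloro-7-oxohept-5-en-2-yl acetate
Conditions: second-generation Hoveyda–Grubbs catalyst (5 mol%), CH2Cl2, 40 °C
Reagents that add atoms: none
Why: Olefin cross-metathesis of the only alkene left in the molecule with an electron-poor partner gives the (E)-enal under thermodynamic control.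

Step 10
Reactants: 18 (2S,3R,5E)-1-[(2R,3R,5R,6S)-5-bromo-3-chloro-6-ethyloxan-2-yl]-3-chloro-7-oxohept-5-en-2-yl acetate
Product: 19 (2S,3R,5E)-1-[(2R,3R,5R,6S)-5-bromo-3-chloro-6-ethyloxan-2-yl]-3-chlorooct-5-en-7-yn-2-yl acetate
Conditions: Me3SiCHN2 (1.2 equiv), LiN(iPr)2, THF, −78 to 0 °C
Reagents that add atoms: trimethylsilyldiazomethane, C[Si](C)(C)C=[N+]=[N-]
Why: Colvin homologation: lithiated trimethylsilyldiazomethane adds to the aldehyde, Peterson elimination and loss of N2 give an alkylidene carbene, and its 1,2-shift gives the terminal alkyne with the E alkene untouched.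

**Compound list**

1 | butanal | CCCC=O | starting material
2 | 3-methylbut-3-en-2-one | CC(=O)C(C)=C | starting material
3 | (R)-2-chlorobutanal | CC[C@@H](Cl)C=O | intermediate
4 | (5S,6R)-6-chloro-5-hydroxy-2-methyloct-1-en-3-one | C=C(C)C(=O)C[C@H](O)[C@H](Cl)CC | intermediate
5 | (3S,5S,6R)-6-chloro-2-methyloct-1-ene-3,5-diol | C=C(C)[C@@H](O)C[C@H](O)[C@H](Cl)CC | intermediate
6 | (2S,3S,5S)-2-ethyl-5-(prop-1-en-2-yl)oxolan-3-ol (all-cis) | CC[C@@H]1O[C@H](C(C)=C)C[C@@H]1O | intermediate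
7 | (2S,3R,5S)-3-bromo-2-ethyl-5-(prop-1-en-2-yl)oxolane | CC[C@@H]1O[C@H](C(C)=C)C[C@H]1Br | intermediate
8 | 1-[(2S,4R,5S)-4-bromo-5-ethyloxolan-2-yl]ethan-1-one | CC(=O)[C@H]1O[C@@H](CC)[C@H](Br)C1 | intermediate
9 | pent-4-enal | C=CCCC=O | starting material
10 | (R)-2-chloropent-4-enal | C=CC[C@@H](Cl)C=O | intermediate
11 | (3S,4R)-1-[(2S,4R,5S)-4-bromo-5-ethyloxolan-2-yl]-4-chloro-3-hydroxyhept-6-en-1-one | C=CC[C@@H](Cl)[C@@H](O)CC(=O)[C@H]1O[C@@H](CC)[C@H](Br)C1 | intermediate
12 | acetaldehyde | CC=O | starting material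
13 | (1S,3S,4R)-1-[(2S,4R,5S)-4-bromo-5-ethyloxolan-2-yl]-4-chloro-1-hydroxyhept-6-en-3-yl acetate | C=CC[C@@H](Cl)[C@@H](OC(C)=O)C[C@H](O)[C@H]1O[C@@H](CC)[C@H](Br)C1 | intermediate
14 | (1S,3S,4R)-3-acetoxy-1-[(2S,4R,5S)-4-bromo-5-ethyloxolan-2-yl]-4-chlorohept-6-en-1-yl chloromethanesulfonate | C=CC[C@@H](Cl)[C@@H](OC(C)=O)C[C@H](OS(=O)(=O)CCl)[C@H]1O[C@@H](CC)[C@H](Br)C1 | intermediate
15 | (2S,3R,5S,6R)-6-[(2S,3R)-2-acetoxy-3-chlorohex-5-en-1-yl]-3-bromo-2-ethyl-1-oxoniabicyclo[3.1.0]hexane chloromethanesulfonate | C=CC[C@@H](Cl)[C@@H](OC(C)=O)C[C@H]1[O+]2[C@@H](CC)[C@H](Br)C[C@@H]12.[O-]S(=O)(=O)CCl | intermediate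
16 | (2S,3R)-1-[(2R,3R,5R,6S)-5-bromo-3-chloro-6-ethyloxan-2-yl]-3-chlorohex-5-en-2-yl acetate | C=CC[C@@H](Cl)[C@H](C[C@H]1O[C@@H](CC)[C@H](Br)C[C@H]1Cl)OC(C)=O | intermediate
17 | (E)-but-2-enal | C/C=C/C=O | starting material
18 | (2S,3R,5E)-1-[(2R,3R,5R,6S)-5-bromo-3-chloro-6-ethyloxan-2-yl]-3-chloro-7-oxohept-5-en-2-yl acetate | O=C/C=C/C[C@@H](Cl)[C@H](C[C@H]1O[C@@H](CC)[C@H](Br)C[C@H]1Cl)OC(C)=O | intermediate
19 | (2S,3R,5E)-1-[(2R,3R,5R,6S)-5-bromo-3-chloro-6-ethyloxan-2-yl]-3-chlorooct-5-en-7-yn-2-yl acetate | C#C/C=C/C[C@@H](Cl)[C@H](C[C@H]1O[C@@H](CC)[C@H](Br)C[C@H]1Cl)OC(C)=O | target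

**Step count and risks**

Total: 10 steps. Steps 1 and 6 are each a telescoped α-chlorination/aldol in which the α-chloroaldehyde is used crude; counted separately, the total would be 12. Longest linear sequence: 10 steps (1 → 19).

The three steps most likely to fail:

Step 8, the proposed chloride-terminated ring expansion. Three things can go wrong: chloride may attack the sulfonate 14 directly at C9, the C7 acetate carbonyl may capture C9 through a six-membered acyloxonium ion, or the oxonium ion 15 may open at C9 instead of C10. The fallback uses known chemistry, sets out from 13 and returns at 16. The same chloromethanesulfonate 14 is solvolysed in buffered aqueous 1,4-dioxane (2,6-lutidine, 60 °C), the water-terminated form of the established expansion. This gives (2S,3R)-1-[(2R,3R,5R,6S)-5-bromo-6-ethyl-3-hydroxyoxan-2-yl]-3-chlorohex-5-en-2-yl acetate F2, with the C10 hydroxyl axial. Because chlorine must end where this oxygen sits, C10 is then inverted twice. Mitsunobu inversion (chloroacetic acid, PPh3, diisopropyl azodicarboxylate, toluene, 0 °C) gives (2S,3R)-1-[(2R,3S,5R,6S)-5-bromo-3-(2-chloroacetoxy)-6-ethyloxan-2-yl]-3-chlorohex-5-en-2-yl acetate F3. Selective removal of the chloroacetate with thiourea (NaHCO3, EtOH, 50 °C) leaves the C7 acetate and gives (2S,3R)-1-[(2R,3S,5R,6S)-5-bromo-6-ethyl-3-hydroxyoxan-2-yl]-3-chlorohex-5-en-2-yl acetate F4. Appel chlorination with inversion (CCl4, (n-C8H17)3P, toluene, 80 °C) then gives 16.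

Step 7, the Evans–Tishchenko reduction. SmI2 may reduce the secondary bromide, and the aldol 11 can undergo retro-aldol cleavage or acetyl migration. The fallback sets out from 11 and returns at 13, replacing intramolecular hydride transfer by acylation followed by reagent-controlled reduction. Acid-catalysed acetylation (Ac2O, Sc(OSO2CF3)3 1 mol%, MeCN, −20 °C) gives (3S,4R)-1-[(2S,4R,5S)-4-bromo-5-ethyloxolan-2-yl]-4-chloro-1-oxohept-6-en-3-yl acetate F1. Reduction of the C9 ketone with (R)-2-methyl-CBS-oxazaborolidine and catecholborane (toluene, −78 °C) then gives 13; the reagent sense is matched with the Felkin preference of the α-alkoxy ketone for the (9S) alcohol.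

Step 10, the Colvin homologation. The lithiated diazo reagent may attack the acetate or eliminate HCl or HBr. The fallback sets out from 16, bypasses enal 18 and returns at 19, building the enyne by cross-coupling under near-neutral conditions. Cross-metathesis of 16 with vinylboronic acid pinacol ester (second-generation Grubbs catalyst, CH2Cl2, 40 °C) gives (2S,3R,5E)-1-[(2R,3R,5R,6S)-5-bromo-3-chloro-6-ethyloxan-2-yl]-3-chloro-6-(4,4,5,5-tetramethyl-1,3,2-dioxaborolan-2-yl)hex-5-en-2-yl acetate F5. Suzuki–Miyaura coupling with (bromoethynyl)tri(propan-2-yl)silane (Pd(PPh3)4, K3PO4, THF/H2O, rt) gives (2S,3R,5E)-1-[(2R,3R,5R,6S)-5-bromo-3-chloro-6-ethyloxan-2-yl]-3-chloro-8-[tri(propan-2-yl)silyl]oct-5-en-7-yn-2-yl acetate F6. Buffered desilylation (Bu4NF, AcOH, THF, 0 °C) then gives 19.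

**Further compounds**

F1 | step 7 | (3S,4R)-1-[(2S,4R,5S)-4-bromo-5-ethyloxolan-2-yl]-4-chloro-1-oxohept-6-en-3-yl acetate | C=CC[C@@H](Cl)[C@@H](OC(C)=O)CC(=O)[C@H]1O[C@@H](CC)[C@H](Br)C1
F2 | step 8 | (2S,3R)-1-[(2R,3R,5R,6S)-5-bromo-6-ethyl-3-hydroxyoxan-2-yl]-3-chlorohex-5-en-2-yl acetate | C=CC[C@@H](Cl)[C@H](C[C@H]1O[C@@H](CC)[C@H](Br)C[C@H]1O)OC(C)=O
F3 | step 8 | (2S,3R)-1-[(2R,3S,5R,6S)-5-bromo-3-(2-chloroacetoxy)-6-ethyloxan-2-yl]-3-chlorohex-5-en-2-yl acetate | C=CC[C@@H](Cl)[C@H](C[C@H]1O[C@@H](CC)[C@H](Br)C[C@@H]1OC(=O)CCl)OC(C)=O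
F4 | step 8 | (2S,3R)-1-[(2R,3S,5R,6S)-5-bromo-6-ethyl-3-hydroxyoxan-2-yl]-3-chlorohex-5-en-2-yl acetate | C=CC[C@@H](Cl)[C@H](C[C@H]1O[C@@H](CC)[C@H](Br)C[C@@H]1O)OC(C)=O
F5 | step 10 | (2S,3R,5E)-1-[(2R,3R,5R,6S)-5-bromo-3-chloro-6-ethyloxan-2-yl]-3-chloro-6-(4,4,5,5-tetramethyl-1,3,2-dioxaborolan-2-yl)hex-5-en-2-yl acetate | CC1(C)OB(/C=C/C[C@@H](Cl)[C@H](C[C@H]2O[C@@H](CC)[C@H](Br)C[C@H]2Cl)OC(C)=O)OC1(C)C
F6 | step 10 | (2S,3R,5E)-1-[(2R,3R,5R,6S)-5-bromo-3-chloro-6-ethyloxan-2-yl]-3-chloro-8-[tri(propan-2-yl)silyl]oct-5-en-7-yn-2-yl acetate | CC(C)[Si](C#C/C=C/C[C@@H](Cl)[C@H](C[C@H]1O[C@@H](CC)[C@H](Br)C[C@H]1Cl)OC(C)=O)(C(C)C)C(C)C
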